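## The problem

Compound 10 is an acyclic 1,7-diarylheptanoid: a seven-carbon chain ends in two 4-hydroxyphenyl rings, and C3 and C5 carry oxygen in an anti (3R,5R) 1,3-relationship, C3 as an acetate and C5 as a free hydroxyl. The chain is easy to assemble, because the C3/C5 oxygen pattern is that of a β-diketone with two identical 2-arylethyl arms. The real task is the absolute and relative configuration of two carbinols that lie between methylene groups, with no ring or neighbouring stereocentre to lean on. One centre could direct the other only through 1,3-induction on a β-hydroxy ketone, which still leaves the first centre to a reagent, so in practice both centres must come from an external chiral agent. The C2 symmetry of the parent diol helps twice: a wrong event at one centre gives the meso series, a separable diastereomer and not the enantiomer, and the two hydroxyls are homotopic, so mono-acetylation gives one compound whichever oxygen is acylated and 1,3-acetyl migration in 10 is degenerate. The groups that will not survive rough treatment are the secondary acetate (base, nucleophiles), the free phenols (acidic, readily acylated and oxidised), and any β-oxygenated ketone met on the way, which can eliminate to an enone. The feature that makes the key step possible is that C3 and C5 are secondary carbinols, each epimerisable through its C3 or C5 ketone by reversible dehydrogenation, while the target is itself an O-acetate of the (3R,5R)-diol. An enzyme that acetylates only R-configured carbinols can therefore set the configuration and deliver the acetyl group in one operation.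

## Retrosynthesis

**10 from 9.** The two phenolic O–CH2Ph bonds are cut last. Benzyl ethers are chosen because they come off by neutral hydrogenolysis, which does not touch a secondary acetate. Silyl ethers would need fluoride and methyl ethers a Lewis acid, and both endanger the ester. C3 and C5 lie two carbons beyond the benzylic positions C1 and C7, so their C–O bonds are not benzylic and are safe. Precursor 9 differs from 10 only by the two benzyl groups.

**9 from 8.** One O–acetyl bond is restored in the retrosynthetic sense, leading back to the C2-symmetric diacetate 8. Forward, one of two homotopic acetates is removed, so no site selectivity is needed, only control of the extent of cleavage. This is preferred to stripping both acetates and re-acylating once, because one of the acetyl groups installed in the stereochemistry-setting step stays in the natural product and a step is saved.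

**8 from 5 and 6.** Both O–C(acyl) bonds and both stereocentres are disconnected together, leading to the stereorandom diol 5 and the acyl donor 6. The neighbouring cut, enantioselective formation of the C3–H and C5–H bonds on a diketone, is known chemistry but sets only the configuration and leaves the acetate for later. The cut chosen makes the acetylation itself stereo-determining and lets a precursor with no stereochemical information converge on one isomer. The forward reaction asks for a lipase that acylates only R carbinols at C3 and C5, with the oxygenated arm through C4 read as the large group. It also asks for a ruthenium hydrogen-transfer catalyst that epimerises free carbinols faster than the slow-reacting configurations are acylated.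

**5 from 4.** The C3–H and C5–H bonds are cut, leading to diketone 4. Since the next step corrects every stereoisomer, a simple unselective hydride reduction suffices.

**4 from 3 and 2.** The C6–C7 bond is cut, leading to the monoarylated diketone 3 and the benzylic chloride 2. Forward, the dianion of 3 must be alkylated at its remaining methyl group and not at the C5 methylene beside the arm already in place. The condensation route through an unsaturated diketone would need an alkene hydrogenation that spares benzyl ethers, and a one-flask twofold alkylation would leave the amount of base at the second stage less well defined. Isolating 3 lets the second dianion be formed from pure material with a measured quantity of base.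

**3 from 1 and 2.** The C1–C2 bond of the heptane chain is cut, leading to the five-carbon diketone 1 and a further molecule of 2. Alkylation of the diketone dianion at a terminal carbon is the standard way to extend a β-diketone at its methyl group, and it carries the benzyl ether in from the start. Both starting materials are commercial.

## Roads not taken

**Alternative 1:** The chain is cut at C2–C3 and C5–C6. Propane-1,3-diol A1 supplies C3 to C5 and two molecules of allyl acetate A2 supply the flanking carbons. In the forward step a cyclometalated iridium C,O-benzoate catalyst, generated from [Ir(cod)Cl]2 (monovalent iridium) and a chiral biaryl bisphosphine, dehydrogenates each primary alcohol to the aldehyde and allylates it. This gives (4R,6R)-nona-1,8-diene-4,6-diol A3 with both stereocentres under catalyst control.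
- Merits: an achiral three-carbon diol is turned into the anti diol in one C–C bond-forming step, with the statistical enantiomeric amplification of a two-fold reaction and no preformed organometallic reagent.
- Weak point: each allyl group brings three carbons, but the target has only two between carbinol and arene. The terminal CH2 of A3 would have to be replaced by the aryl ring at both ends. That means alkene transposition followed by cross-metathesis with 1-(benzyloxy)-4-ethenylbenzene A4, or ozonolysis followed by aryl addition and deoxygenation. Diol protection, hydrogenation and the mono-acetate problem follow.
- Comparison: in stereochemical certainty this road is better than the chosen one, since the key step is established chemistry. The chosen plan sets against it a carbon skeleton of exactly the right length after two alkylations of 1 with 2, and an acetate that arrives in the stereo-determining step. The several corrective steps on A3 decide the matter.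

**Alternative 2:** The cut is at the C3–H and C5–H bonds of the unprotected diketone 1,7-bis(4-hydroxyphenyl)heptane-3,5-dione A5. Forward, A5 is hydrogenated with H2 over RuCl2[(R)-BINAP] (divalent ruthenium). Chelation of the β-dicarbonyl unit, and then of the β-hydroxy ketone, lets the catalyst control both reductions and gives (3R,5R)-1,7-bis(4-hydroxyphenyl)heptane-3,5-diol A6.
- Merits: the reaction class is fully precedented for β-diketones, no protecting groups are needed, and A5 is about two steps from 1 by condensation with an aromatic aldehyde and hydrogenation.
- Weak points: A6 has four hydroxyl groups, and the single acetate must go to one carbinol beside two phenols that are acylated more readily. This forces a cyclic orthoester detour or protection after all. Pressure equipment and a costly ligand are also required.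
- Comparison: this road is one to two steps shorter and more certain than the chosen plan, and that has to be said plainly. The chosen plan sets against it that configuration and the O–acetyl bond are made together from a stereorandom precursor, with an inexpensive enzyme at ambient pressure. Errors of the enzyme surface mainly as a separable meso diastereomer, and success would extend dynamic acetylation to 1,3-diols without a methyl carbinol. The known hydrogenation can be run on the protected diketone 4, so it is kept as the fallback for the key step.

**Alternative 3:** The cut is at C1–C2 and C6–C7. C2 to C6 come from (2S,2'S)-2,2'-methylenebis(oxirane) A7 and the benzylic carbons from 4-(benzyloxy)benzylmagnesium chloride A8, prepared from 2. Forward, A8 with catalytic CuI (monovalent copper) opens both oxiranes of A7 at their unsubstituted carbons. This gives (3R,5R)-1,7-bis[4-(benzyloxy)phenyl]heptane-3,5-diol A9, with the configuration untouched because the stereogenic C–O bonds are not broken.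
- Merits: the stereochemistry is secured before the coupling, the regiochemistry of terminal epoxide opening is reliable, and A9 would reach 9 by mono-acetylation.
- Weak points: A7 is a volatile, alkylating building block that takes several steps to make, and its own stereocentres come from an asymmetric reduction, so the stereochemical problem is moved and not removed. Electron-rich benzylic Grignard reagents such as A8 homocouple readily while they are formed. The acetate still needs a separate step.
- Comparison: the stereochemical outcome is more certain than in the chosen plan. Counted from commercial materials the chosen plan is at least as short and avoids preparing A7. It has to offset its enzymatic uncertainty with the diastereomeric purge at 8 and a precedented fallback.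

Key step: step 4

Remark on the chemistry: diketones 3 and 4 are written as diketo tautomers although they exist largely as chelated enols; this does not change the reactions proposed.

## Route

Step 1
Reactants: 1 pentane-2,4-dione; 2 4-(benzyloxy)benzyl chloride
Product: 3 6-[4-(benzyloxy)phenyl]hexane-2,4-dione
Conditions: LiN(iPr)2 (2.1 equiv), THF, −78 → 0 °C; 2 (0.95 equiv), 0 °C; aq. NH4Cl
Reagents that add atoms: none
Why: γ-Alkylation of a β-diketone dianion: the terminal carbanion is far more nucleophilic than the delocalised central position and displaces the benzylic chloride by SN2. A slight deficit of 2 keeps the product, which remains as its unreactive monoenolate, from being alkylated a second time in the same flask.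

Step 2
Reactants: 3 6-[4-(benzyloxy)phenyl]hexane-2,4-dione; 2 4-(benzyloxy)benzyl chloride
Product: 4 1,7-bis[4-(benzyloxy)phenyl]heptane-3,5-dione
Conditions: LiN(iPr)2 (2.1 equiv), THF, −78 → 0 °C; 2 (1.0 equiv), 0 °C; aq. NH4Cl
Reagents that add atoms: none
Why: Second γ-alkylation of a β-diketone dianion: the first equivalent of base removes the acidic C3 proton of 3 and the second removes a proton from the C1 methyl group, the less substituted and kinetically preferred terminus. The resulting primary carbanion displaces the benzylic chloride by SN2, so the second arm enters at the end opposite the first and the symmetrical diketone results.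

Step 3
Reactants: 4 1,7-bis[4-(benzyloxy)phenyl]heptane-3,5-dione
Product: 5 1,7-bis[4-(benzyloxy)phenyl]heptane-3,5-diol (meso and racemic forms together)
Conditions: NaBH4 (excess), MeOH/THF, 0 °C → rt; aq. NH4Cl
Reagents that add atoms: none
Why: Borohydride reduction of both carbonyl groups; the protic medium keeps the enolised diketone in equilibrium with its reducible keto form and the benzyl ethers are inert. No selectivity is needed because every stereoisomer of 5 is a substrate of step 4.

Step 4
Reactants: 5 1,7-bis[4-(benzyloxy)phenyl]heptane-3,5-diol (all stereoisomers); 6 isopropenyl acetate
Product: 8 (3R,5R)-1,7-bis[4-(benzyloxy)phenyl]heptane-3,5-diyl diacetate, via the C5-epimeric (3R)-monoacetate 7 (not isolated)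
Conditions: immobilised Burkholderia cepacia lipase, Ru(CO)2Cl(η5-C5Ph5) (divalent ruthenium, 5 mol %), KOtBu (5 mol %), Na2CO3, 6 (3 equiv), toluene, 40 °C, Ar
Reagents that add atoms: isopropenyl acetate (6), CC(=C)OC(C)=O
Why: Proposed new method: KOtBu converts Ru(CO)2Cl(η5-C5Ph5) into its tert-butoxide, which exchanges with every free carbinol of 5 and of monoacetate 7, and reversible β-hydride elimination to the ruthenium-bound ketone followed by hydride return scrambles C3 and C5. The lipase is acetylated at its active-site serine by 6 (acetone leaves, so the transfer cannot reverse; two molecules of 6 are consumed per molecule of 5) and passes the acetyl group only to a carbinol whose larger arm fits its large pocket; by the empirical size rule for lipases this is the R configuration at C3 and C5, provided the β-oxygenated arm through C4 is read as the large group and the unbranched 2-arylethyl arm sits in the medium pocket. Acetates cannot form ruthenium alkoxides and are stereochemically frozen, so meso and racemic 5 drain through 7 into the single (3R,5R)-diacetate 8, both new stereocentres being set by the enzyme and not by the substrate. No ring closes. The closest known reaction type is the ruthenium/lipase dynamic kinetic asymmetric transformation of 1,3-diols with methyl carbinols into (R,R)-diacetates; new here is that neither carbinol has a methyl group, so the enzyme must tell a 2-arylethyl arm from a 2-oxygenated alkyl arm. The step needs R-selectivity at both centres and epimerisation that is faster than acylation of S carbinols and faster than 1,3-acetyl migration in the syn isomer of 7; the substrate feature relied on is the branch at the β-carbon of the large arm, which grows further once it carries an acetate.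

Step 5
Reactants: 8 (3R,5R)-1,7-bis[4-(benzyloxy)phenyl]heptane-3,5-diyl diacetate
Product: 9 (3R,5R)-1,7-bis[4-(benzyloxy)phenyl]-5-hydroxyheptan-3-yl acetate
Conditions: K2CO3 (0.2 equiv), MeOH/THF, 0 °C, AcOH quench near half conversion of the acetate groups; recovered 8 resubmitted
Reagents that add atoms: none
Why: Base-catalysed transesterification (partial methanolysis): the two acetates of 8 are homotopic, so loss of either gives the same compound 9, and acetyl migration between O3 and O5 of 9 is degenerate. Only acyl–oxygen bonds break, so C3 and C5 keep their configuration.

Step 6
Reactants: 9 (3R,5R)-1,7-bis[4-(benzyloxy)phenyl]-5-hydroxyheptan-3-yl acetate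
Product: 10 (3R,5R)-5-hydroxy-1,7-bis(4-hydroxyphenyl)heptan-3-yl acetate (CNP0132544.1)
Conditions: H2 (1 atm), Pd/C, EtOAc, rt
Reagents that add atoms: none
Why: Catalytic hydrogenolysis of the two aryl benzyl ethers under neutral, non-nucleophilic conditions, which leave the secondary acetate in place. The C3–O and C5–O bonds are not benzylic (C3 and C5 lie two carbons beyond C1 and C7) and are not cleaved, so the configuration is retained.

## Compound list

1 | pentane-2,4-dione | CC(=O)CC(C)=O | starting material
2 | 4-(benzyloxy)benzyl chloride [1-(benzyloxy)-4-(chloromethyl)benzene] | ClCc1ccc(OCc2ccccc2)cc1 | starting material
3 | 6-[4-(benzyloxy)phenyl]hexane-2,4-dione | CC(=O)CC(=O)CCc1ccc(OCc2ccccc2)cc1 | intermediate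
4 | 1,7-bis[4-(benzyloxy)phenyl]heptane-3,5-dione | O=C(CCc1ccc(OCc2ccccc2)cc1)CC(=O)CCc1ccc(OCc2ccccc2)cc1 | intermediate
5 | 1,7-bis[4-(benzyloxy)phenyl]heptane-3,5-diol, meso and racemic forms together | OC(CCc1ccc(OCc2ccccc2)cc1)CC(O)CCc1ccc(OCc2ccccc2)cc1 | intermediate
6 | isopropenyl acetate (prop-1-en-2-yl acetate) | CC(=C)OC(C)=O | starting material
7 | (3R)-1,7-bis[4-(benzyloxy)phenyl]-5-hydroxyheptan-3-yl acetate, both C5 epimers (not isolated) | CC(=O)O[C@H](CCc1ccc(OCc2ccccc2)cc1)CC(O)CCc1ccc(OCc2ccccc2)cc1 | intermediate
8 | (3R,5R)-1,7-bis[4-(benzyloxy)phenyl]heptane-3,5-diyl diacetate | CC(=O)O[C@H](CCc1ccc(OCc2ccccc2)cc1)C[C@H](OC(C)=O)CCc1ccc(OCc2ccccc2)cc1 | intermediate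
9 | (3R,5R)-1,7-bis[4-(benzyloxy)phenyl]-5-hydroxyheptan-3-yl acetate | CC(=O)O[C@H](CCc1ccc(OCc2ccccc2)cc1)C[C@H](O)CCc1ccc(OCc2ccccc2)cc1 | intermediate
10 | (3R,5R)-5-hydroxy-1,7-bis(4-hydroxyphenyl)heptan-3-yl acetate | CC(=O)O[C@H](CCc1ccc(O)cc1)C[C@H](O)CCc1ccc(O)cc1 | target

## Step count and risks

Total steps: 6. Longest linear sequence: 6 steps, from 1 to 10. Steps 1, 3 and 6 are routine; the uncertain ones follow.

**Step 4 (key step, proposed new method).**
- What may go wrong: recognition by the lipase may be insufficient. Both arms at each carbinol begin with a methylene group, so acylation may be slow or poorly R-selective.
- A slow second acylation lets 1,3-acetyl migration in the syn isomer of 7 expose an R carbinol beside an S acetate, which diverts material to the meso-diacetate.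
- Release of the transient β-acetoxy ketone from ruthenium, followed by loss of acetic acid, is a further drain.
- Limiting factor: the wrong enantiomer needs two enzyme errors, so imperfect selection should appear mainly as meso-diacetate. That is a diastereomer of 8 and removable by chromatography or crystallisation, so the cost is throughput and not enantiomeric purity.
- Fallback (known chemistry): the route is left at diketone 4. Asymmetric hydrogenation of both carbonyl groups with H2 over RuCl2[(R)-BINAP] (divalent ruthenium) in MeOH/CH2Cl2 should give (3R,5R)-1,7-bis[4-(benzyloxy)phenyl]heptane-3,5-diol F1, the benzyl ethers being inert to the homogeneous catalyst. Acetylation of both hydroxyls with acetic anhydride, pyridine and catalytic 4-(dimethylamino)pyridine returns to the route at 8.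

**Step 2.**
- What may go wrong: competing deprotonation at the C5 methylene of 3, or proton exchange between the dianion and the product enolate. Either would cause alkylation on the side that already carries an arm, or a second alkylation of the product, with loss of the symmetrical diketone.
- Fallback: it sets out from 1 and so also bypasses step 1. A boron-templated double aldol condensation (B2O3, B(OnBu)3, n-BuNH2, EtOAc, then dilute HCl) with purchased 4-(benzyloxy)benzaldehyde F2 masks the central methylene as a boron chelate and should give (1E,6E)-1,7-bis[4-(benzyloxy)phenyl]hepta-1,6-diene-3,5-dione F3. Hydrogenation of the two enone C=C bonds with H2 over RhCl(PPh3)3 (monovalent rhodium), which cannot hydrogenolyse benzyl ethers, returns to the route at 4.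

**Step 5.**
- What may go wrong: over-cleavage. The hydroxyl freed by the first methanolysis can assist cleavage of its neighbour, so the mono-acetate may not accumulate beyond the statistical level and much material would cycle as recovered 8 and diol.
- Fallback: it sets out from 8. Complete methanolysis (K2CO3, MeOH, rt) gives (3R,5R)-1,7-bis[4-(benzyloxy)phenyl]heptane-3,5-diol F1, the compound already described under step 4. Treatment with trimethyl orthoacetate and catalytic camphorsulfonic acid in CH2Cl2 should close the cyclic orthoester (4R,6R)-4,6-bis{2-[4-(benzyloxy)phenyl]ethyl}-2-methoxy-2-methyl-1,3-dioxane F4. Mild aqueous acetic acid opens F4 to exactly one acetate and one hydroxyl, returning to the route at 9.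

## Further compounds

F1 | step 4 | (3R,5R)-1,7-bis[4-(benzyloxy)phenyl]heptane-3,5-diol | O[C@H](CCc1ccc(OCc2ccccc2)cc1)C[C@H](O)CCc1ccc(OCc2ccccc2)cc1
F2 | step 2 | 4-(benzyloxy)benzaldehyde (purchased partner of the fallback) | O=Cc1ccc(OCc2ccccc2)cc1
F3 | step 2 | (1E,6E)-1,7-bis[4-(benzyloxy)phenyl]hepta-1,6-diene-3,5-dione | O=C(/C=C/c1ccc(OCc2ccccc2)cc1)CC(=O)/C=C/c1ccc(OCc2ccccc2)cc1
F4 | step 5 | (4R,6R)-4,6-bis{2-[4-(benzyloxy)phenyl]ethyl}-2-methoxy-2-methyl-1,3-dioxane | COC1(C)O[C@H](CCc2ccc(OCc3ccccc3)cc2)C[C@@H](CCc2ccc(OCc3ccccc3)cc2)O1
A1 | alternative 1 | propane-1,3-diol | OCCCO
A2 | alternative 1 | allyl acetate | CC(=O)OCC=C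
A3 | alternative 1 | (4R,6R)-nona-1,8-diene-4,6-diol | O[C@H](CC=C)C[C@H](O)CC=C
A4 | alternative 1 | 1-(benzyloxy)-4-ethenylbenzene | C=Cc1ccc(OCc2ccccc2)cc1
A5 | alternative 2 | 1,7-bis(4-hydroxyphenyl)heptane-3,5-dione | O=C(CCc1ccc(O)cc1)CC(=O)CCc1ccc(O)cc1
A6 | alternative 2 | (3R,5R)-1,7-bis(4-hydroxyphenyl)heptane-3,5-diol | O[C@H](CCc1ccc(O)cc1)C[C@H](O)CCc1ccc(O)cc1
A7 | alternative 3 | (2S,2'S)-2,2'-methylenebis(oxirane) | C1O[C@H]1C[C@H]1CO1
A8 | alternative 3 | 4-(benzyloxy)benzylmagnesium chloride | Cl[Mg]Cc1ccc(OCc2ccccc2)cc1
A9 | alternative 3 | (3R,5R)-1,7-bis[4-(benzyloxy)phenyl]heptane-3,5-diol (identical with F1) | O[C@H](CCc1ccc(OCc2ccccc2)cc1)C[C@H](O)CCc1ccc(OCc2ccccc2)cc1
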